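**Retrosynthetic overview**

1. Ring numbering: C1 is the quinone carbonyl between C2 (OMe) and C6 (side chain), C4 is the other carbonyl, and the side chain is C1'H2–C2'H(OAc)–C13H27. Without the C1 oxygen the ring is a 5-alkylresorcinol, with oxygens on C2 and C4 and the chain on C6. This alternating pattern is that of an acetate-derived ring whose starter unit carries the C2' oxygen, and the strategy rests on it.
2. Target ⇐ para-oxidation at C1 (oxygen added last) of a 3-methoxy-5-alkylphenol that already carries the C2' acetate ⇐ aromatisation of a symmetric 5-substituted cyclohexane-1,3-dione, in which the C2 and C4 oxygens are equivalent.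
3. The only ring is closed in one flask from two acyclic halves: dimethyl malonate and (R,E)-6-silyloxynonadec-3-en-2-one, by Michael addition (bond C1–C6) followed by Claisen closure (bond C2–C3).
4. Enone ⇐ cross metathesis of methyl vinyl ketone with the silyl ether of (R)-heptadec-1-en-4-ol ⇐ enantioselective allylboration of tetradecanal, which sets the only stereocentre (C2', R).

Key step: step 4

Remark on the chemistry: the TBS ether is not expected to survive the hydrogen iodide released in step 6, so its removal is planned there, and the acetate is installed before the base-sensitive methoxyquinone is formed.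

**Route**

Step 1
Reactants: 1 tetradecanal; 2 allylboronic acid pinacol ester
Product: 4 (R)-heptadec-1-en-4-ol, via homoallyl pinacol borate 3 (not isolated)
Conditions: 2 (1.2 equiv), (S)-TRIP [(S)-3,3'-bis(2,4,6-triisopropylphenyl)-1,1'-binaphthyl-2,2'-diyl hydrogen phosphate] (5 mol %), toluene, −30 °C; then H2O, rt
Reagents that add atoms: none
Why: Chiral phosphoric acid-catalysed allylboration through a closed chair (Zimmerman–Traxler-type) transition state in which the acid binds a boronate oxygen and the formyl hydrogen; the (S)-catalyst should deliver the allyl group to the Si face of the aldehyde, which gives the R carbinol.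

Step 2
Reactants: 4 (R)-heptadec-1-en-4-ol
Product: 5 (R)-tert-butyl(heptadec-1-en-4-yloxy)dimethylsilane
Conditions: TBSCl (1.2 equiv), imidazole (2.5 equiv), DMF, rt
Reagents that add atoms: tert-butyldimethylsilyl chloride, CC(C)(C)[Si](C)(C)Cl
Why: Imidazole-promoted silylation (Corey protocol) of an unhindered secondary alcohol, which masks the oxygen against vinylogous retro-aldol and elimination in the later base steps and does not touch the stereocentre.

Step 3
Reactants: 5 (R)-tert-butyl(heptadec-1-en-4-yloxy)dimethylsilane; 6 methyl vinyl ketone
Product: 7 (R,E)-6-[(tert-butyldimethylsilyl)oxy]nonadec-3-en-2-one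
Conditions: 6 (3 equiv), second-generation Grubbs catalyst (H2IMes)(PCy3)Cl2Ru=CHPh (3 mol %), CH2Cl2, 40 °C
Reagents that add atoms: none
Why: Olefin cross metathesis between a readily dimerising terminal alkene and an electron-poor enone that does not self-couple, so the cross product should dominate with the thermodynamic E geometry, while the silyl ether and the allylic-remote stereocentre are inert to the ruthenium carbene.

Step 4
Reactants: 7 (R,E)-6-[(tert-butyldimethylsilyl)oxy]nonadec-3-en-2-one; 8 dimethyl malonate
Product: 10 methyl 6-[(2R)-2-(tert-butyldimethylsilyloxy)pentadecyl]-2,4-dioxocyclohexane-1-carboxylate, via Michael adduct 9 (not isolated)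
Conditions: 8 (1.2 equiv), NaOMe (1.05 equiv), MeOH, 0 °C; 7 added, 0 °C to rt; then reflux; AcOH (1.1 equiv), 0 °C
Reagents that add atoms: none
Why: Sodium dimethyl malonate adds 1,4 to the β-carbon of enone 7 (ring bond C1–C6) to give keto diester 9, and after proton exchange the methyl ketone enolate attacks one malonate ester carbonyl in a Claisen (Dieckmann-type) condensation (ring bond C2–C3), expelling methoxide. The closest known reaction is the classical Michael–Claisen annulation of malonates with alk-3-en-2-ones that leads to 5-alkylresorcinols such as olivetol. The six-membered carbocycle closes in a 6-(enolexo)-exo-trig mode, and the reversible sequence is drawn forward because 10 is deprotonated to its stabilised 1,3-dicarbonyl enolate, which consumes the one equivalent of base. The two new ring stereocentres (C1 and C6 of the cyclohexane) are not controlled beyond the thermodynamic trans preference of the epimerisable C1, and both disappear on aromatisation, whereas C2' lies outside every acidic system and stays R. The step needs conjugate addition to win over γ-deprotonation of 7, which would expel the δ-silyloxy group and give a dienone. This is secured by pre-forming the weakly basic malonate anion with less than one equivalent of methoxide per malonate and adding the enone cold before heating.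

Step 5
Reactants: 10 methyl 6-[(2R)-2-(tert-butyldimethylsilyloxy)pentadecyl]-2,4-dioxocyclohexane-1-carboxylate
Product: 12 5-[(2R)-2-(tert-butyldimethylsilyloxy)pentadecyl]cyclohexane-1,3-dione, via keto acid 11 (not isolated)
Conditions: NaOH (2 M aq., 4 equiv), MeOH, reflux; then 0 °C, 1 M HCl to pH 4; 50 °C until CO2 evolution ends
Reagents that add atoms: none
Why: Ester saponification followed by decarboxylation of the β-keto acid through the usual cyclic six-membered transition state on gentle acidification, conditions that a secondary alkyl TBS ether should tolerate and that leave a dione with a mirror plane through C5.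

Step 6
Reactants: 12 5-[(2R)-2-(tert-butyldimethylsilyloxy)pentadecyl]cyclohexane-1,3-dione
Product: 15 3-[(2R)-2-hydroxypentadecyl]-5-methoxyphenol, via methyl enol ether 13 (not isolated), via silylated methoxyphenol 14 (not isolated)
Conditions: I2 (2 equiv), MeOH, reflux; then aq. Na2S2O3
Reagents that add atoms: methanol, CO
Why: Iodine–methanol oxidative aromatisation, in which acid-catalysed formation of vinylogous ester 13, α-iodination and loss of HI give the dienone tautomer of the phenol; the second oxygen stays a carbonyl until it emerges as the free phenol, the symmetry of 12 makes the choice of oxygen irrelevant, and the HI released should methanolyse the silyl ether in the same flask without touching the C2' configuration.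

Step 7
Reactants: 15 3-[(2R)-2-hydroxypentadecyl]-5-methoxyphenol
Product: 16 3-[(2R)-2-acetoxypentadecyl]-5-methoxyphenyl acetate
Conditions: Ac2O (3 equiv), pyridine (4 equiv), DMAP (4-dimethylaminopyridine, 5 mol %), CH2Cl2, 0 °C to rt
Reagents that add atoms: acetic anhydride, CC(=O)OC(C)=O
Why: Nucleophile-catalysed O-acetylation of both hydroxyl groups with retention at C2', done on the robust arene so that the quinone never meets acylation conditions.

Step 8
Reactants: 16 3-[(2R)-2-acetoxypentadecyl]-5-methoxyphenyl acetate
Product: 17 (2R)-1-(3-hydroxy-5-methoxyphenyl)pentadecan-2-yl acetate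
Conditions: pyrrolidine (1.5 equiv), THF, 0 °C to rt
Reagents that add atoms: none
Why: Chemoselective aminolysis of an aryl ester, whose phenoxide is a far better leaving group than the alkoxide of the secondary alkyl acetate, so only the phenol should be released.

Step 9
Reactants: 17 (2R)-1-(3-hydroxy-5-methoxyphenyl)pentadecan-2-yl acetate
Product: 18 (2R)-1-(5-methoxy-3,6-dioxocyclohexa-1,4-dien-1-yl)pentadecan-2-yl acetate
Conditions: (KSO3)2NO (2.5 equiv), aq. KH2PO4 (pH 6), acetone/H2O, rt
Reagents that add atoms: potassium nitrosodisulfonate (Fremy's salt), [K+].[K+].[O-]S(=O)(=O)N([O])S(=O)(=O)[O-]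
Why: Teuber oxidation, in which one nitrosodisulfonate radical removes the phenolic hydrogen, a second couples at the open para carbon C1 between the methoxy group and the side chain, and loss of imidodisulfonate gives the 1,4-quinone; the near-neutral buffer should leave the acetate and the stereocentre untouched.

**Compound list**

1 | tetradecanal | CCCCCCCCCCCCCC=O | starting material
2 | allylboronic acid pinacol ester (2-allyl-4,4,5,5-tetramethyl-1,3,2-dioxaborolane) | C=CCB1OC(C)(C)C(C)(C)O1 | starting material
3 | (R)-2-(heptadec-1-en-4-yloxy)-4,4,5,5-tetramethyl-1,3,2-dioxaborolane | CCCCCCCCCCCCC[C@H](CC=C)OB1OC(C)(C)C(C)(C)O1 | intermediate (not isolated)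
4 | (R)-heptadec-1-en-4-ol | CCCCCCCCCCCCC[C@H](CC=C)O | intermediate
5 | (R)-tert-butyl(heptadec-1-en-4-yloxy)dimethylsilane | CCCCCCCCCCCCC[C@H](CC=C)O[Si](C)(C)C(C)(C)C | intermediate
6 | methyl vinyl ketone (but-3-en-2-one) | CC(=O)C=C | starting material
7 | (R,E)-6-[(tert-butyldimethylsilyl)oxy]nonadec-3-en-2-one | CCCCCCCCCCCCC[C@H](C/C=C/C(C)=O)O[Si](C)(C)C(C)(C)C | intermediate
8 | dimethyl malonate | COC(=O)CC(=O)OC | starting material
9 | dimethyl 2-[(6R)-6-(tert-butyldimethylsilyloxy)-2-oxononadecan-4-yl]malonate (both C4 epimers) | CCCCCCCCCCCCC[C@H](CC(CC(C)=O)C(C(=O)OC)C(=O)OC)O[Si](C)(C)C(C)(C)C | intermediate (not isolated)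
10 | methyl 6-[(2R)-2-(tert-butyldimethylsilyloxy)pentadecyl]-2,4-dioxocyclohexane-1-carboxylate (ring diastereomers and enol forms) | CCCCCCCCCCCCC[C@H](CC1CC(=O)CC(=O)C1C(=O)OC)O[Si](C)(C)C(C)(C)C | intermediate
11 | 6-[(2R)-2-(tert-butyldimethylsilyloxy)pentadecyl]-2,4-dioxocyclohexane-1-carboxylic acid | CCCCCCCCCCCCC[C@H](CC1CC(=O)CC(=O)C1C(=O)O)O[Si](C)(C)C(C)(C)C | intermediate (not isolated)
12 | 5-[(2R)-2-(tert-butyldimethylsilyloxy)pentadecyl]cyclohexane-1,3-dione | CCCCCCCCCCCCC[C@H](CC1CC(=O)CC(=O)C1)O[Si](C)(C)C(C)(C)C | intermediate
13 | 5-[(2R)-2-(tert-butyldimethylsilyloxy)pentadecyl]-3-methoxycyclohex-2-en-1-one (both C5 epimers) | CCCCCCCCCCCCC[C@H](CC1CC(=O)C=C(OC)C1)O[Si](C)(C)C(C)(C)C | intermediate (not isolated)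
14 | 3-[(2R)-2-(tert-butyldimethylsilyloxy)pentadecyl]-5-methoxyphenol | CCCCCCCCCCCCC[C@H](Cc1cc(O)cc(OC)c1)O[Si](C)(C)C(C)(C)C | intermediate (not isolated)
15 | 3-[(2R)-2-hydroxypentadecyl]-5-methoxyphenol | CCCCCCCCCCCCC[C@H](Cc1cc(O)cc(OC)c1)O | intermediate
16 | 3-[(2R)-2-acetoxypentadecyl]-5-methoxyphenyl acetate | CCCCCCCCCCCCC[C@H](Cc1cc(OC(C)=O)cc(OC)c1)OC(C)=O | intermediate
17 | (2R)-1-(3-hydroxy-5-methoxyphenyl)pentadecan-2-yl acetate | CCCCCCCCCCCCC[C@H](Cc1cc(O)cc(OC)c1)OC(C)=O | intermediate
18 | (2R)-1-(5-methoxy-3,6-dioxocyclohexa-1,4-dien-1-yl)pentadecan-2-yl acetate | CCCCCCCCCCCCC[C@H](CC1=CC(=O)C=C(OC)C1=O)OC(C)=O | target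

**Step count**

Total: 9 steps. Longest linear sequence: 9 steps (1 to 18).

**Steps most likely to fail**

Step 4 (key step). What may go wrong: γ-deprotonation of the enone with vinylogous loss of silanolate, or reversal of the Michael addition during the hot Claisen stage, may outrun ring closure. Fallback: the roles of the two halves are exchanged. It sets out from 5 and comes back to the route at 10. Cross metathesis of 5 with methyl acrylate (second-generation Grubbs catalyst, CH2Cl2, 40 °C) should give methyl (R,E)-5-[(tert-butyldimethylsilyl)oxy]octadec-2-enoate F1, which is much less γ-acidic than the enone. Heating F1 with methyl acetoacetate and NaOMe in MeOH should give, by Michael addition of the acetoacetate anion, dimethyl 2-acetyl-3-[(2R)-2-(tert-butyldimethylsilyloxy)pentadecyl]pentanedioate F2. The acetyl methyl enolate of F2 then closes onto the side-chain ester, and this Claisen step leads to the same cyclohexanedione ester 10.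

Step 6. What may go wrong: over-methylation to the dimethyl ether, iodination of the electron-rich ring, incomplete dehydrogenation, or attack of hydrogen iodide on the free C2' alcohol. Fallback: a stepwise dehydrogenation without halogen or strong acid. It sets out from 12 and comes back at 15.
- O-Methylation of 12 with Me3SiCHN2 in MeOH/toluene should give vinylogous ester 13, now isolated.
- Kinetic deprotonation at C6 with LiN(iPr)2 (THF, −78 °C) and trapping with Me3SiCl should give tert-butyl({(2R)-1-[5-methoxy-3-(trimethylsilyloxy)cyclohexa-2,4-dien-1-yl]pentadecan-2-yl}oxy)dimethylsilane F3.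
- Saegusa–Ito dehydrogenation of F3 with Pd(OAc)2 (divalent palladium, MeCN, rt) should give the cross-conjugated dienone, which tautomerises to phenol 14.
- Bu4NF in THF then removes the silyl group to give 15.

Step 1. What may go wrong: insufficient facial selectivity with an unbranched aliphatic aldehyde, which matters because the enantiomeric purity fixed here cannot be raised later. Fallback: the stereocentre is taken from the chiral pool. This fallback does not draw on a numbered compound: it replaces 1 and 2 by commercial (R)-epichlorohydrin (ClC[C@H]1CO1) and comes back to the route at 4.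
- Opening at the terminal carbon with dodecylmagnesium bromide and catalytic CuI (THF, −30 °C) should give (R)-1-chloropentadecan-2-ol F4.
- NaOH in Et2O closes F4 to (R)-2-tridecyloxirane F5.
- Vinylmagnesium bromide with catalytic CuI (THF, −20 °C) opens F5 at its CH2 group to give 4.
- No bond to the stereocentre is made or broken at any stage.

Further compounds
F1 | step 4 | methyl (R,E)-5-[(tert-butyldimethylsilyl)oxy]octadec-2-enoate | CCCCCCCCCCCCC[C@H](C/C=C/C(=O)OC)O[Si](C)(C)C(C)(C)C
F2 | step 4 | dimethyl 2-acetyl-3-[(2R)-2-(tert-butyldimethylsilyloxy)pentadecyl]pentanedioate | CCCCCCCCCCCCC[C@H](CC(CC(=O)OC)C(C(C)=O)C(=O)OC)O[Si](C)(C)C(C)(C)C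
F3 | step 6 | tert-butyl({(2R)-1-[5-methoxy-3-(trimethylsilyloxy)cyclohexa-2,4-dien-1-yl]pentadecan-2-yl}oxy)dimethylsilane | CCCCCCCCCCCCC[C@H](CC1CC(OC)=CC(O[Si](C)(C)C)=C1)O[Si](C)(C)C(C)(C)C
F4 | step 1 | (R)-1-chloropentadecan-2-ol | CCCCCCCCCCCCC[C@H](CCl)O
F5 | step 1 | (R)-2-tridecyloxirane | CCCCCCCCCCCCC[C@@H]1CO1
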